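## Retrosynthetic overview
1. No ring is formed. Both benzene rings are bought already dibrominated, because late bromination would go ortho/para to the free OH, which is the wrong pattern.
2. Final FGI: the ring-B OH comes from CHO by Baeyer–Villiger oxidation and formate cleavage. This same CHO is the activator for the ether-forming step.
3. Key disconnection: the diaryl ether C–O bond, made by SNAr of 3,5-dibromo-2-methoxyphenol on 3,5-dibromo-2-fluorobenzaldehyde.
4. The ring-A phenol comes from 3,5-dibromo-2-methoxybenzaldehyde by the same CHO → OH oxidation.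
5. Forward order: make the ring-A phenol, join the rings, then unveil the ring-B phenol.

Assumption: the target has no stereocentre and no configurationally stable axis, so it is achiral and needs no stereocontrol; 1 and 4 are taken as catalogue compounds.

## Route

Step 1
Reactants: 1 3,5-dibromo-2-methoxybenzaldehyde
Product: 3 3,5-dibromo-2-methoxyphenol, via aryl formate 2 (not isolated)
Conditions: mCPBA (1.5 equiv), CH2Cl2, 0 °C → reflux, 16 h; aq. Na2SO3/NaHCO3 wash; crude 2, 2 M NaOH, MeOH, rt, 30 min; 1 M HCl work-up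
Reagents that add atoms: mCPBA (3-chloroperoxybenzoic acid), O=C(OO)c1cccc(Cl)c1
Why: Baeyer–Villiger (Dakin-type) oxidation, in which the Criegee adduct collapses by 1,2-aryl shift assisted by the ortho-OMe donor and the labile formate 2 is then saponified; C–Br and OMe are inert and no stereocentre is formed.

Step 2
Reactants: 3 3,5-dibromo-2-methoxyphenol; 4 3,5-dibromo-2-fluorobenzaldehyde
Product: 5 3,5-dibromo-2-(3,5-dibromo-2-methoxyphenoxy)benzaldehyde
Conditions: K2CO3 (1.5 equiv), dry DMF, N2, 80 °C, 12 h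
Reagents that add atoms: none
Why: SNAr (addition–elimination), in which the phenoxide of 3 attacks C–F, the only halogen ortho to the formyl acceptor, while both C–Br bonds are meta to CHO and stay untouched without a metal catalyst; no stereocentre is formed.

Step 3
Reactants: 5 3,5-dibromo-2-(3,5-dibromo-2-methoxyphenoxy)benzaldehyde
Product: 7 3,5-dibromo-2-(3,5-dibromo-2-methoxyphenoxy)phenol, via diaryl ether formate 6 (not isolated)
Conditions: mCPBA (2 equiv), CH2Cl2, reflux, 24 h; aq. Na2SO3/NaHCO3 wash; crude 6, 2 M NaOH, MeOH, 0 °C → rt, 30 min; 1 M HCl work-up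
Reagents that add atoms: mCPBA (3-chloroperoxybenzoic acid), O=C(OO)c1cccc(Cl)c1
Why: Baeyer–Villiger oxidation with migration of the ortho-aryloxy-substituted ring, followed by formate saponification at rt, where the unactivated ring A cannot undergo Smiles migration, so the OH ends exactly where CHO stood; no stereocentre is formed.

## Compound list
1 | 3,5-dibromo-2-methoxybenzaldehyde | COc1c(Br)cc(Br)cc1C=O | starting material
2 | 3,5-dibromo-2-methoxyphenyl formate | COc1c(Br)cc(Br)cc1OC=O | intermediate
3 | 3,5-dibromo-2-methoxyphenol | COc1c(Br)cc(Br)cc1O | intermediate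
4 | 3,5-dibromo-2-fluorobenzaldehyde | O=Cc1cc(Br)cc(Br)c1F | starting material
5 | 3,5-dibromo-2-(3,5-dibromo-2-methoxyphenoxy)benzaldehyde | COc1c(Br)cc(Br)cc1Oc1c(C=O)cc(Br)cc1Br | intermediate
6 | 3,5-dibromo-2-(3,5-dibromo-2-methoxyphenoxy)phenyl formate | COc1c(Br)cc(Br)cc1Oc1c(OC=O)cc(Br)cc1Br | intermediate
7 | 3,5-dibromo-2-(3,5-dibromo-2-methoxyphenoxy)phenol (achiral) | COc1c(Br)cc(Br)cc1Oc1c(O)cc(Br)cc1Br | target

Total step count: 3
Longest linear sequence: 3 steps (1 → 3 → 5 → 7)

## Steps most likely to fail, with fallbacks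

**Step 3 (highest risk).** Ring B of 5 has two Br meta to the migrating carbon, and its doubly ortho-flanked ether oxygen is twisted out of conjugation. The Criegee adduct may therefore lose the formyl H and give the benzoic acid instead of 6. The fallback sets out from 5 and comes back at 7, and it works by removing the formyl hydrogen. MeMgBr (THF, −78 → 0 °C) adds to 5 to give racemic 1-[3,5-dibromo-2-(3,5-dibromo-2-methoxyphenoxy)phenyl]ethan-1-ol F1. Dess–Martin periodinane (CH2Cl2, rt) oxidises it to 1-[3,5-dibromo-2-(3,5-dibromo-2-methoxyphenoxy)phenyl]ethan-1-one F2. CF3CO3H (TFAA, urea·H2O2, Na2HPO4, CH2Cl2) then oxidises this methyl ketone. Methyl is the poorest migrating group, so only the aryl shift is open, and the product is 3,5-dibromo-2-(3,5-dibromo-2-methoxyphenoxy)phenyl acetate F3. NaOH in MeOH at rt gives 7.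

**Step 1.** The same competition between hydride loss and aryl shift applies to the electron-poor ring of 1. The fallback sets out from 1 and comes back at 5, so phenol 3 is bypassed. It replaces the peracid oxidation of the methyl ether with a true Dakin oxidation of the free ortho-hydroxy aldehyde, whose phenoxide drives the aryl migration.
- BBr3 (CH2Cl2, −78 → 0 °C) demethylates 1 to 3,5-dibromo-2-hydroxybenzaldehyde F4.
- H2O2 in aq. NaOH takes F4 through 3,5-dibromo-2-hydroxyphenyl formate F5 to 3,5-dibromobenzene-1,2-diol F6.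
- F6 and one equivalent of 4 (K2CO3 2.2 equiv, DMF, 80 °C) give 3,5-dibromo-2-(3,5-dibromo-2-hydroxyphenoxy)benzaldehyde F7.
- The aryl group should end on the less hindered O-1. Any O-2 ether can equilibrate by Smiles rearrangement over the CHO-activated ring to the isomer that leaves the more acidic ortho/para-dibromo phenoxide free.
- MeI and K2CO3 in acetone at rt, where Smiles migration is slow, then give 5.

**Step 2.** The C–F carbon of 4 is flanked by Br and CHO, and 3 is a weak, ortho-substituted nucleophile. The coupling may therefore stall, or the aldehyde may degrade on long heating. The fallback sets out from 3 and comes back at 7, so 5 and step 3 are bypassed. It uses nitro activation followed by diazonium hydrolysis, the classical route to 2-hydroxydiphenyl ethers.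
- Commercial 4-bromo-1-fluoro-2-nitrobenzene is brominated (NBS, conc. H2SO4, 60 °C) at the position ortho to F and meta to NO2, giving 1,5-dibromo-2-fluoro-3-nitrobenzene F8.
- 3 and F8 (K2CO3, DMF, rt → 50 °C) give 1,5-dibromo-2-(3,5-dibromo-2-methoxyphenoxy)-3-nitrobenzene F9.
- Fe/NH4Cl (EtOH–H2O, 80 °C) reduces F9 to 3,5-dibromo-2-(3,5-dibromo-2-methoxyphenoxy)aniline F10 without touching C–Br.
- NaNO2 in H2SO4/AcOH at 0 °C gives 3,5-dibromo-2-(3,5-dibromo-2-methoxyphenoxy)benzenediazonium hydrogen sulfate F11.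
- F11 is run into boiling dilute H2SO4 to give 7.

## Further compounds
F1 | step 3 | 1-[3,5-dibromo-2-(3,5-dibromo-2-methoxyphenoxy)phenyl]ethan-1-ol (racemic) | COc1c(Br)cc(Br)cc1Oc1c(C(C)O)cc(Br)cc1Br
F2 | step 3 | 1-[3,5-dibromo-2-(3,5-dibromo-2-methoxyphenoxy)phenyl]ethan-1-one | COc1c(Br)cc(Br)cc1Oc1c(C(C)=O)cc(Br)cc1Br
F3 | step 3 | 3,5-dibromo-2-(3,5-dibromo-2-methoxyphenoxy)phenyl acetate | COc1c(Br)cc(Br)cc1Oc1c(OC(C)=O)cc(Br)cc1Br
F4 | step 1 | 3,5-dibromo-2-hydroxybenzaldehyde | O=Cc1cc(Br)cc(Br)c1O
F5 | step 1 | 3,5-dibromo-2-hydroxyphenyl formate | O=COc1cc(Br)cc(Br)c1O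
F6 | step 1 | 3,5-dibromobenzene-1,2-diol | Oc1cc(Br)cc(Br)c1O
F7 | step 1 | 3,5-dibromo-2-(3,5-dibromo-2-hydroxyphenoxy)benzaldehyde | O=Cc1cc(Br)cc(Br)c1Oc1cc(Br)cc(Br)c1O
F8 | step 2 | 1,5-dibromo-2-fluoro-3-nitrobenzene | O=[N+]([O-])c1cc(Br)cc(Br)c1F
F9 | step 2 | 1,5-dibromo-2-(3,5-dibromo-2-methoxyphenoxy)-3-nitrobenzene | COc1c(Br)cc(Br)cc1Oc1c([N+](=O)[O-])cc(Br)cc1Br
F10 | step 2 | 3,5-dibromo-2-(3,5-dibromo-2-methoxyphenoxy)aniline | COc1c(Br)cc(Br)cc1Oc1c(N)cc(Br)cc1Br
F11 | step 2 | 3,5-dibromo-2-(3,5-dibromo-2-methoxyphenoxy)benzenediazonium hydrogen sulfate | COc1c(Br)cc(Br)cc1Oc1c([N+]#N)cc(Br)cc1Br.OS(=O)(=O)[O-]
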